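**Strategy.** Rings A (N1, C2–C5) and B (N1', C2'–C5') are both disconnected at N1–C2 and N1'–C2'. The feature used is that the ring carbons C5–C4–C3–C2–C2'–C3'–C4'–C5' form one linear conjugated chain, with C2–C2' as the central single bond of a diene. A two-fold vinyl-nitrene closure should therefore build both pyrroles in one operation from bis-azide 6, a (2Z,4E,6E,8Z)-tetraene carrying an azide and an ester on each terminal alkene carbon, made from muconaldehyde and ethyl azidoacetate. The esters of product 8 stabilise the bipyrrole, block C5/C5' during β-bromination, and are finally exchanged for bromine by ipso-bromodecarboxylation.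

Key step: step 4

Remark: the target is achiral 3,3',4,4',5,5'-hexabromo-1H,1'H-2,2'-bipyrrole, so only the alkene geometries of 6 need control; bis-azide 6 is assumed to be handled cold, in solution, shielded from light and never concentrated to dryness on scale.

**Step 1**
Reactants: 1 dimethyl (2E,4E)-hexa-2,4-dienedioate (dimethyl trans,trans-muconate)
Product: 2 (2E,4E)-hexa-2,4-diene-1,6-diol
Conditions: i-Bu2AlH (4.5 equiv), CH2Cl2, –78 → 0 °C; aq. KNaC4H4O6 (Rochelle salt) work-up
Reagents that add atoms: none
Why: Hydride reduction of a conjugated ester with i-Bu2AlH proceeds in the 1,2-sense to the allylic alcohol and should leave the (E,E)-diene untouched.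

**Step 2**
Reactants: 2 (2E,4E)-hexa-2,4-diene-1,6-diol
Product: 3 (2E,4E)-hexa-2,4-dienedial (trans,trans-muconaldehyde)
Conditions: activated MnO2 (excess), CH2Cl2, 20 °C; filter, use at once
Reagents that add atoms: none
Why: Allylic alcohol oxidation with MnO2 is selective for allylic carbinols, stops at the enal and should not isomerise the thermodynamically preferred (E,E)-diene.

**Step 3**
Reactants: 3 (2E,4E)-hexa-2,4-dienedial; 4 ethyl azidoacetate (8 equiv)
Product: 6 diethyl (2Z,4E,6E,8Z)-2,9-diazidodeca-2,4,6,8-tetraenedioate, via ethyl (2Z,4E,6E)-2-azido-8-oxoocta-2,4,6-trienoate 5 (not isolated)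
Conditions: NaOEt (8 equiv), EtOH, –15 → 0 °C, slow addition of 3 + 4 to the base; aq. NH4Cl
Reagents that add atoms: none
Why: Knoevenagel condensation of the Hemetsberger–Knittel kind, in which the azidoacetate enolate adds to each enal carbonyl and hydroxide is eliminated to the thermodynamically preferred (Z)-azidoacrylate (azide syn to the chain), while ethoxide matches the ethyl ester and the central (E,E)-diene is carried through unchanged.

**Step 4**
Reactants: 6 diethyl (2Z,4E,6E,8Z)-2,9-diazidodeca-2,4,6,8-tetraenedioate
Product: 8 diethyl 1H,1'H-[2,2'-bipyrrole]-5,5'-dicarboxylate, via ethyl 5-[(1E,3Z)-4-azido-5-ethoxy-5-oxopenta-1,3-dien-1-yl]-1H-pyrrole-2-carboxylate 7 (not isolated)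
Conditions: Rh2(O2CC3F7)4 (5 mol%), CH2Cl2 (0.02 M), 25 → 40 °C, dark, N2
Reagents that add atoms: none
Why: The rhodium carboxylate should decompose each vinyl azide with loss of N2 to a rhodium-bound vinyl nitrene (in equilibrium with its 2H-azirine), whose N–C=C–C=C array undergoes 1,5-electrocyclisation bonding nitrogen to the δ-carbon; a 1,5-hydrogen shift in the resulting 2H-pyrrole then gives the aromatic 1H-pyrrole. The closest known reaction is the Rh2(O2CC3F7)4- or ZnI2-catalysed, or thermal Hemetsberger-type, conversion of 2-azido-2,4-dienoates into 5-substituted pyrrole-2-carboxylates, here run twice on one chain. Ring A closes by bonding N to chain C5 across C2=C3–C4=C5 and ring B by bonding N to chain C6 across C9=C8–C7=C6, each a five-atom electrocyclic closure, so the chain C5–C6 single bond becomes C2–C2' of the bipyrrole; after the first closure, intermediate 7 is a 5-aryl-type dienyl azide, the standard substrate. No stereocentre is formed. The selectivity needed is N–Cδ bonding in preference to seven-membered closure, aziridination or C–H insertion: the (Z)-azidoacrylate geometry holds nitrogen syn to the chain, the (E)-configured C4=C5 and C6=C7 bonds keep the more remote alkene carbons out of reach, and each azide consumes a different alkene of the central diene, so the two closures cannot compete. High dilution should suppress intermolecular nitrene transfer between polyene chains.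

**Step 5**
Reactants: 8 diethyl 1H,1'H-[2,2'-bipyrrole]-5,5'-dicarboxylate
Product: 9 diethyl 3,3',4,4'-tetrabromo-1H,1'H-[2,2'-bipyrrole]-5,5'-dicarboxylate
Conditions: Br2 (4.4 equiv), AcOH, 20 → 50 °C; aq. Na2S2O3
Reagents that add atoms: bromine, BrBr
Why: Electrophilic aromatic bromination can only reach the four β-positions because C2/C2' and C5/C5' are substituted, and the two esters should protect the electron-rich bipyrrole from oxidative degradation.

**Step 6**
Reactants: 9 diethyl 3,3',4,4'-tetrabromo-1H,1'H-[2,2'-bipyrrole]-5,5'-dicarboxylate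
Product: 10 3,3',4,4'-tetrabromo-1H,1'H-[2,2'-bipyrrole]-5,5'-dicarboxylic acid
Conditions: NaOH (10 equiv), EtOH/H2O, 70 °C; then aq. HCl to pH 2, 0 °C, filter
Reagents that add atoms: sodium hydroxide, [Na+].[OH-]
Why: Ester saponification by acyl–oxygen cleavage should proceed on heating, the brominated ring being shielded from hydroxide as its N-anion, and cold acidification should precipitate the diacid before protodecarboxylation can set in.

**Step 7**
Reactants: 10 3,3',4,4'-tetrabromo-1H,1'H-[2,2'-bipyrrole]-5,5'-dicarboxylic acid
Product: 12 3,3',4,4',5,5'-hexabromo-1H,1'H-2,2'-bipyrrole, via 3,3',4,4',5'-pentabromo-1H,1'H-[2,2'-bipyrrole]-5-carboxylic acid 11 (not isolated)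
Conditions: NBS (2.2 equiv), NaHCO3 (4 equiv), DMF/H2O, 0 → 20 °C, dark
Reagents that add atoms: N-bromosuccinimide, O=C1CCC(=O)N1Br
Why: Hunsdiecker-type ipso-bromodecarboxylation of a pyrrole-2-carboxylic acid, in which electrophilic bromine attacks the carboxylate-bearing α-carbon (the most nucleophilic ring position) and loss of CO2 restores aromaticity, once on each ring.

**Compound list**
1 | dimethyl (2E,4E)-hexa-2,4-dienedioate (dimethyl trans,trans-muconate) | COC(=O)/C=C/C=C/C(=O)OC | starting material
2 | (2E,4E)-hexa-2,4-diene-1,6-diol | OC/C=C/C=C/CO | intermediate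
3 | (2E,4E)-hexa-2,4-dienedial (trans,trans-muconaldehyde) | O=C/C=C/C=C/C=O | intermediate
4 | ethyl azidoacetate | CCOC(=O)CN=[N+]=[N-] | starting material
5 | ethyl (2Z,4E,6E)-2-azido-8-oxoocta-2,4,6-trienoate | CCOC(=O)/C(N=[N+]=[N-])=C/C=C/C=C/C=O | intermediate (not isolated)
6 | diethyl (2Z,4E,6E,8Z)-2,9-diazidodeca-2,4,6,8-tetraenedioate | CCOC(=O)/C(N=[N+]=[N-])=C/C=C/C=C/C=C(\N=[N+]=[N-])C(=O)OCC | intermediate
7 | ethyl 5-[(1E,3Z)-4-azido-5-ethoxy-5-oxopenta-1,3-dien-1-yl]-1H-pyrrole-2-carboxylate | CCOC(=O)c1ccc([nH]1)/C=C/C=C(\N=[N+]=[N-])C(=O)OCC | intermediate (not isolated)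
8 | diethyl 1H,1'H-[2,2'-bipyrrole]-5,5'-dicarboxylate | CCOC(=O)c1ccc([nH]1)-c1ccc([nH]1)C(=O)OCC | intermediate
9 | diethyl 3,3',4,4'-tetrabromo-1H,1'H-[2,2'-bipyrrole]-5,5'-dicarboxylate | CCOC(=O)c1[nH]c(c(Br)c1Br)-c1[nH]c(C(=O)OCC)c(Br)c1Br | intermediate
10 | 3,3',4,4'-tetrabromo-1H,1'H-[2,2'-bipyrrole]-5,5'-dicarboxylic acid | OC(=O)c1[nH]c(c(Br)c1Br)-c1[nH]c(C(=O)O)c(Br)c1Br | intermediate
11 | 3,3',4,4',5'-pentabromo-1H,1'H-[2,2'-bipyrrole]-5-carboxylic acid | OC(=O)c1[nH]c(c(Br)c1Br)-c1[nH]c(Br)c(Br)c1Br | intermediate (not isolated)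
12 | 3,3',4,4',5,5'-hexabromo-1H,1'H-2,2'-bipyrrole | Brc1[nH]c(-c2[nH]c(Br)c(Br)c2Br)c(Br)c1Br | target

**Total step count:** 7
**Longest linear sequence:** 7 steps (1 → 12); ethyl azidoacetate 4 enters at step 3.

**Steps most likely to fail**

Step 4. Intermolecular nitrene transfer between polyene chains may outrun the intramolecular closures and lead to oligomers, or the sequence may stall after the first ring when the NH-pyrrole of 7 ties up the catalyst. The fallback gives up the two-directional closure and builds the rings one after the other, so that no molecule ever carries two azides. It sets out from dialdehyde 3, which is condensed with only one equivalent of 4 (NaOEt, EtOH, –15 °C, 3 in excess and recovered) to give mono-azide 5, this time isolated. Single closure of 5 (Rh2(O2CC3F7)4 in CH2Cl2, or toluene at 110 °C) should give ethyl 5-[(E)-3-oxoprop-1-en-1-yl]-1H-pyrrole-2-carboxylate F1. A second Hemetsberger–Knittel condensation of F1 with 4 should give 7, which is isolated and closed thermally in toluene at 110 °C without catalyst; the route is rejoined at 8.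

Step 3. Conjugate addition of the enolate to the doubly activated diene, base-induced oligomerisation of the dialdehyde, and loss of N2 from the azidoacetate anion may all outpace the two carbonyl condensations, or the reaction may stop at the aldol stage. The fallback separates C–C bond formation from dehydration. It sets out from 3: addition of 4 with NaOEt in EtOH at –40 °C and a cold AcOH quench should give diethyl (4E,6E)-2,9-diazido-3,8-dihydroxydeca-4,6-dienedioate F2 as a diastereomer mixture. Treatment with MsCl/Et3N in CH2Cl2 (–20 → 20 °C) should pass through diethyl (4E,6E)-2,9-diazido-3,8-bis(methanesulfonyloxy)deca-4,6-dienedioate F3 (not isolated), which eliminates under the amine to the (Z,Z)-bis-azidoacrylate; the route is rejoined at 6.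

Step 7. Ipso attack on the strongly deactivated tetrabromo acid may be slow enough that NBS degrades the bipyrrole oxidatively instead. The fallback removes the carboxyl groups before any bromine is introduced. It sets out from 8: saponification (NaOH, aq. EtOH, reflux; HCl) should give 1H,1'H-[2,2'-bipyrrole]-5,5'-dicarboxylic acid F4. Thermal decarboxylation (NaOH, ethylene glycol, about 180 °C, or vacuum sublimation) should give 1H,1'H-2,2'-bipyrrole F5. Exhaustive electrophilic bromination of all six free ring positions with NBS (6 equiv, THF, –78 → 0 °C, dark) then rejoins the route at target 12, replacing steps 5 to 7.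

**Further compounds**
F1 | step 4 | ethyl 5-[(E)-3-oxoprop-1-en-1-yl]-1H-pyrrole-2-carboxylate | CCOC(=O)c1ccc([nH]1)/C=C/C=O
F2 | step 3 | diethyl (4E,6E)-2,9-diazido-3,8-dihydroxydeca-4,6-dienedioate (diastereomer mixture) | CCOC(=O)C(N=[N+]=[N-])C(O)/C=C/C=C/C(O)C(N=[N+]=[N-])C(=O)OCC
F3 | step 3 | diethyl (4E,6E)-2,9-diazido-3,8-bis(methanesulfonyloxy)deca-4,6-dienedioate (diastereomer mixture, not isolated) | CCOC(=O)C(N=[N+]=[N-])C(OS(C)(=O)=O)/C=C/C=C/C(OS(C)(=O)=O)C(N=[N+]=[N-])C(=O)OCC
F4 | step 7 | 1H,1'H-[2,2'-bipyrrole]-5,5'-dicarboxylic acid | OC(=O)c1ccc([nH]1)-c1ccc([nH]1)C(=O)O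
F5 | step 7 | 1H,1'H-2,2'-bipyrrole | c1cc([nH]c1)-c1ccc[nH]1
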